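## Retrosynthetic overview

1. The target is cut at the phthalide C3–C1' bond: a nickel-hydride, enantioconvergent radical hydroalkylation joins a spiroketal terminal alkene with racemic 3-bromo-5,7-dimethoxyphthalide and sets 3R in the last step.
2. The spiroketal alkene comes from acetone N,N-dimethylhydrazone, (R)-2-(hex-5-enyl)oxirane and (R)-propylene oxide: one-pot double azaenolate epoxide opening, then acid hydrolysis closes both tetrahydrofuran rings at once.
3. The (R)-epoxide comes from (R)-epichlorohydrin and pent-4-enyl Grignard reagent.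
4. The bromophthalide comes from Wohl–Ziegler bromination of 5,7-dimethoxyphthalide, itself made by carboxylate-directed C–H alkylation/lactonisation of 2,4-dimethoxybenzoic acid with CH2Br2; the acid comes from resorcinol (Kolbe–Schmitt, O-methylation).
5. Ring order: the benzene ring is bought; the two spiroketal rings (step 2) and the lactone ring (step 5) are built on separate branches; the union is last.

Assumption: the one-carbon reagents KHCO3/CO2, MeI and CH2Br2 are treated as reagents, not as numbered starting materials.

## Route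

Step 1
Reactants: 1 5-bromopent-1-ene; 2 (R)-epichlorohydrin
Product: 5 (2R)-2-(hex-5-en-1-yl)oxirane, via pent-4-en-1-ylmagnesium bromide 3 (not isolated), via (2R)-1-chlorooct-7-en-2-ol 4 (not isolated)
Conditions: Mg, THF, rt; CuI (5 mol%), 2, −40 → 0 °C; then 5 M aq. NaOH, rt
Reagents that add atoms: none
Why: Copper-catalysed Grignard opening of epichlorohydrin at the epoxide CH2 followed by Williamson closure of the chlorohydrin leaves the C–O stereocentre untouched, so (R)-2 gives (R)-5.

Step 2
Reactants: 6 acetone N,N-dimethylhydrazone; 5 (2R)-2-(hex-5-en-1-yl)oxirane; 7 (R)-propylene oxide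
Product: 11 (2R,5S,7R)-2-(hex-5-en-1-yl)-7-methyl-1,6-dioxaspiro[4.4]nonane, via hydrazone mono-alkoxide 8 (not isolated), via hydrazone diol 9 (not isolated), via dihydroxy ketone 10 (not isolated)
Conditions: 6, n-BuLi (1.05 equiv), THF, −78 → 0 °C; 5 (0.9 equiv), rt; n-BuLi (1.1 equiv), −78 → 0 °C; 7 (2 equiv), rt; 2 M HCl, THF, rt; SiO2 chromatography
Reagents that add atoms: none
Why: Corey–Enders azaenolate alkylation opens each terminal epoxide at CH2 (the second deprotonation occurs at the remaining methyl), so 2R and 7R are carried over from 5 and 7, and acid hydrolysis of the hydrazone triggers thermodynamic spiroketalisation to a roughly 1:1 pair of C5 epimers, from which the 5S epimer is isolated while the 5R epimer is re-equilibrated (PPTS, CH2Cl2) and recycled.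

Step 3
Reactants: 12 resorcinol
Product: 13 2,4-dihydroxybenzoic acid
Conditions: KHCO3, H2O, CO2 (1 atm), 100 °C; then HCl
Reagents that add atoms: carbon dioxide O=C=O (supplied through potassium hydrogencarbonate [K+].OC([O-])=O)
Why: Kolbe–Schmitt carboxylation of the resorcinol anion takes place at C4, ortho and para to the two hydroxyl groups, giving β-resorcylic acid.

Step 4
Reactants: 13 2,4-dihydroxybenzoic acid
Product: 15 2,4-dimethoxybenzoic acid, via methyl 2,4-dimethoxybenzoate 14 (not isolated)
Conditions: MeI (4 equiv), K2CO3, DMF, 50 °C; then 3 M aq. NaOH, 90 °C; HCl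
Reagents that add atoms: iodomethane CI
Why: Williamson methylation of both phenols and the carboxylate is followed in the same pot by saponification of the methyl ester.

Step 5
Reactants: 15 2,4-dimethoxybenzoic acid
Product: 17 5,7-dimethoxy-2-benzofuran-1(3H)-one, via potassium 2-(bromomethyl)-4,6-dimethoxybenzoate 16 (not isolated)
Conditions: Pd(OAc)2 (10 mol%), K2HPO4 (3 equiv), CH2Br2 (solvent), 140 °C, sealed tube
Reagents that add atoms: dibromomethane BrCBr
Why: Carboxylate-directed ortho-C–H palladation (C6–H is the only ortho hydrogen), alkylation by CH2Br2 and intramolecular SN2 lactonisation give the phthalide with the methoxy groups at C5 and C7 (C–H alkylation/lactonisation of benzoic acids with dihalomethanes).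

Step 6
Reactants: 17 5,7-dimethoxy-2-benzofuran-1(3H)-one
Product: 18 rac-3-bromo-5,7-dimethoxy-2-benzofuran-1(3H)-one
Conditions: NBS (1.05 equiv), AIBN (5 mol%), PhCF3, 85 °C, visible light; used crude
Reagents that add atoms: N-bromosuccinimide O=C1CCC(=O)N1Br
Why: Wohl–Ziegler radical bromination attacks the benzylic, α-oxygenated C3–H, with the non-polar solvent and radical initiation chosen to hold back ionic ring bromination; the racemate is acceptable because step 7 is stereoconvergent.

Step 7
Reactants: 11 (2R,5S,7R)-2-(hex-5-en-1-yl)-7-methyl-1,6-dioxaspiro[4.4]nonane; 18 rac-3-bromo-5,7-dimethoxy-2-benzofuran-1(3H)-one (1.5 equiv)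
Product: 19 (3R)-5,7-dimethoxy-3-{6-[(2R,5S,7R)-7-methyl-1,6-dioxaspiro[4.4]nonan-2-yl]hexyl}-2-benzofuran-1(3H)-one
Conditions: NiBr2·glyme (10 mol%), (4S,4'S)-2,2'-(propane-2,2-diyl)bis(4-phenyl-4,5-dihydro-1,3-oxazole) (12 mol%), (MeO)2MeSiH (2.5 equiv), KF (3 equiv), DMA/THF, 0 °C → rt
Reagents that add atoms: none
Why: Proposed new method: a chiral nickel hydride inserts the terminal alkene of 11 anti-Markovnikov to a primary alkylnickel, monovalent nickel abstracts bromine from either enantiomer of 18 to give one planar benzylic α-acyloxy C3 radical, and capture of this radical followed by C(sp3)–C(sp3) reductive elimination from trivalent nickel forms the C3–C1' bond and sets 3R under ligand control (the ligand antipode is used if the sense proves opposite, and any 3S diastereomer is removed by chromatography); the closest known reaction types are the NiH-catalysed enantioconvergent hydroalkylation of terminal olefins with racemic α-bromo amides and the nickel-catalysed enantioconvergent alkylation of racemic acyclic α-haloalkyl esters, of which 18 is a cyclic benzylic congener.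

## Compound list

1 | 5-bromopent-1-ene | C=CCCCBr | starting material
2 | (R)-epichlorohydrin, (2R)-2-(chloromethyl)oxirane | ClC[C@H]1CO1 | starting material
3 | pent-4-en-1-ylmagnesium bromide | C=CCCC[Mg]Br | intermediate
4 | (2R)-1-chlorooct-7-en-2-ol | ClC[C@H](O)CCCCC=C | intermediate
5 | (2R)-2-(hex-5-en-1-yl)oxirane | C=CCCCC[C@@H]1CO1 | intermediate
6 | acetone N,N-dimethylhydrazone | CC(C)=NN(C)C | starting material
7 | (R)-propylene oxide, (2R)-2-methyloxirane | C[C@@H]1CO1 | starting material
8 | lithium (5R)-2-(2,2-dimethylhydrazinylidene)undec-10-en-5-olate | [Li+].CC(=NN(C)C)CC[C@H]([O-])CCCCC=C | intermediate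
9 | (2R,8R)-5-(2,2-dimethylhydrazinylidene)tetradec-13-ene-2,8-diol | C[C@@H](O)CCC(=NN(C)C)CC[C@H](O)CCCCC=C | intermediate
10 | (2R,8R)-2,8-dihydroxytetradec-13-en-5-one | C[C@@H](O)CCC(=O)CC[C@H](O)CCCCC=C | intermediate
11 | (2R,5S,7R)-2-(hex-5-en-1-yl)-7-methyl-1,6-dioxaspiro[4.4]nonane | C=CCCCC[C@@H]1CC[C@]3(CC[C@@H](C)O3)O1 | intermediate
12 | resorcinol | Oc1cccc(O)c1 | starting material
13 | 2,4-dihydroxybenzoic acid | OC(=O)c1ccc(O)cc1O | intermediate
14 | methyl 2,4-dimethoxybenzoate | COC(=O)c1ccc(OC)cc1OC | intermediate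
15 | 2,4-dimethoxybenzoic acid | COc1ccc(C(O)=O)c(OC)c1 | intermediate
16 | potassium 2-(bromomethyl)-4,6-dimethoxybenzoate | [K+].COc1cc(CBr)c(C([O-])=O)c(OC)c1 | intermediate
17 | 5,7-dimethoxy-2-benzofuran-1(3H)-one | COc1cc(OC)c2c(c1)COC2=O | intermediate
18 | rac-3-bromo-5,7-dimethoxy-2-benzofuran-1(3H)-one | COc1cc(OC)c2c(c1)C(Br)OC2=O | intermediate
19 | (3R)-5,7-dimethoxy-3-{6-[(2R,5S,7R)-7-methyl-1,6-dioxaspiro[4.4]nonan-2-yl]hexyl}-2-benzofuran-1(3H)-one | COc1cc(OC)c2c(c1)[C@@H](CCCCCC[C@@H]1CC[C@]3(CC[C@@H](C)O3)O1)OC2=O | target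

## Step count and risks

Total step count: 7. Longest linear sequence: 5 steps (12 → 13 → 15 → 17 → 18 → 19; steps 3 to 7).

**Step 7** is the most likely to fail: the coupling is new for a 3-bromophthalide, and 18 may be hydrodebrominated to 17, hydrolysed, or coupled with low enantioselectivity. The fallback sets out from 11 and comes back at 19. Alkene 11 is hydroborated and oxidised (9-BBN, THF; NaBO3·4H2O) to 6-[(2R,5S,7R)-7-methyl-1,6-dioxaspiro[4.4]nonan-2-yl]hexan-1-ol F1. Buffered Appel iodination (I2, PPh3, imidazole, CH2Cl2, 0 °C) gives (2R,5S,7R)-2-(6-iodohexyl)-7-methyl-1,6-dioxaspiro[4.4]nonane F2. Zinc insertion (Zn dust, LiCl, THF, 40 °C) gives {6-[(2R,5S,7R)-7-methyl-1,6-dioxaspiro[4.4]nonan-2-yl]hexyl}zinc iodide F3. F3 and rac-18 are then joined in a nickel/bis(oxazoline)-catalysed enantioconvergent Negishi coupling (NiBr2·glyme, THF/DMA, −20 °C). This forms the same C3–C1' bond through the same C3 radical but with a preformed nucleophile, the arrangement closest to the known α-haloalkyl ester couplings, and gives 19.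

**Step 6** is second: the dimethoxy-substituted ring of 17 may be brominated ionically at C4 or C6 instead of at C3. The fallback sets out from 17 and comes back at 18, replacing the radical bromination by a polar one. Lactone 17 is deprotonated at C3 (LiN(SiMe3)2, THF, −78 °C) to lithium 5,7-dimethoxy-2-benzofuran-1-olate F4. This enolate is cannulated into excess 1,2-dibromo-1,1,2,2-tetrachloroethane at −78 °C; the inverse addition limits alkylation of the enolate by the product, and 18 results.

**Step 5** is third: the electron-rich acid 15 may protodecarboxylate on divalent palladium at 140 °C, or be alkylated at oxygen. The fallback sets out from 15 and comes back at 17. Carboxylate-directed ortho-lithiation (s-BuLi/TMEDA, 2.2 equiv, THF, −78 °C) gives lithium 2-lithio-4,6-dimethoxybenzoate F5; this is the regiochemistry established for 2-methoxybenzoic acid, though competing lithiation between the two methoxy groups must be checked. Quenching with DMF and acidifying gives 3-hydroxy-5,7-dimethoxy-2-benzofuran-1(3H)-one F6. Reduction of F6 with NaBH4 in aqueous NaOH, then acidification with HCl, closes the lactone to 17.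

## Further compounds

F1 | step 7 | 6-[(2R,5S,7R)-7-methyl-1,6-dioxaspiro[4.4]nonan-2-yl]hexan-1-ol | OCCCCCC[C@@H]1CC[C@]3(CC[C@@H](C)O3)O1
F2 | step 7 | (2R,5S,7R)-2-(6-iodohexyl)-7-methyl-1,6-dioxaspiro[4.4]nonane | ICCCCCC[C@@H]1CC[C@]3(CC[C@@H](C)O3)O1
F3 | step 7 | {6-[(2R,5S,7R)-7-methyl-1,6-dioxaspiro[4.4]nonan-2-yl]hexyl}zinc iodide | I[Zn]CCCCCC[C@@H]1CC[C@]3(CC[C@@H](C)O3)O1
F4 | step 6 | lithium 5,7-dimethoxy-2-benzofuran-1-olate | [Li+].[O-]c1occ2cc(OC)cc(OC)c12
F5 | step 5 | lithium 2-lithio-4,6-dimethoxybenzoate | [Li+].[Li]c1cc(OC)cc(OC)c1C([O-])=O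
F6 | step 5 | 3-hydroxy-5,7-dimethoxy-2-benzofuran-1(3H)-one | COc1cc(OC)c2c(c1)C(O)OC2=O
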